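**Plan**
- The target is the meso 3,3′-biflavanone (2S,3R,2′R,3′S); its two halves are mirror images, so only relative configuration has to be controlled.
- Retrosynthetic cuts, in order: both aryl ether bonds O1–C8a and O1′–C8a′ of the pyranone rings C (double SNAr); both aryl ketone bonds C4–C4a and C4′–C4a′ (Weinreb ketone synthesis); the central C3–C3′ bond (oxidative enolate dimerization); C2–C3 (Claisen acylation).
- Forward: rings A and B are bought as arenes; the C2–C3 unit is made, dimerized through C3–C3′, reduced and arylated; the two rings C are closed last, both in one operation.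
- Enabling feature: in each half O1 sits on C8a, which is ortho to the C4 carbonyl on ring A. A C8a–F bond of a 2-fluoroaryl ketone is therefore activated for displacement by the C2 alkoxide, and the same carbonyl makes C3 epimerizable.
- Stereochemistry: C3/C3′ are fixed as meso by equilibration and crystallization of 4. C2/C2′ are relayed from them in one chelation-controlled double reduction, with opposite sense at the two ends. C3/C3′ finally settle 2,3-trans under thermodynamic control after ring closure.

Key step: step 5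

Remark: the SMILES is read as the achiral meso diastereomer, so no enantioselective step is planned; all four phenols are carried as benzyl ethers.

**Step 1**
Reactants: 1 4-(benzyloxy)benzoyl chloride; 2 N-methoxy-N-methylacetamide
Product: 3 3-[4-(benzyloxy)phenyl]-N-methoxy-N-methyl-3-oxopropanamide
Conditions: LiN(i-Pr)2 (2.1 equiv), 2 (2.0 equiv), THF, −78 °C; then 1, −78 → −40 °C; aq. NH4Cl
Reagents that add atoms: none
Why: Claisen-type C-acylation of the lithium amide enolate by the acid chloride should give the β-keto Weinreb amide, the second equivalent of enolate deprotonating the product and so preventing a second acylation; no stereocentre is formed.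

**Step 2**
Reactants: 3 3-[4-(benzyloxy)phenyl]-N-methoxy-N-methyl-3-oxopropanamide (2 equiv)
Product: 4 meso-(2R,3S)-2,3-bis[4-(benzyloxy)benzoyl]-N1,N4-dimethoxy-N1,N4-dimethylbutanediamide
Conditions: NaH (1.0 equiv), THF, 0 °C; I2 (0.5 equiv), 0 → 25 °C; then Et3N (cat.), EtOH, 25 °C, crystallization
Reagents that add atoms: none
Why: Oxidative dimerization of a β-dicarbonyl enolate (α-iodination, then SN2 displacement of iodide by a second enolate) should form the C3–C3′ bond; both new centres lie between two carbonyl groups, so the meso and racemic diastereomers interconvert through the enol under catalytic base, and the meso form is to be drawn off by crystallization while the mother liquor re-equilibrates.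

**Step 3**
Reactants: 4 meso-(2R,3S)-2,3-bis[4-(benzyloxy)benzoyl]-N1,N4-dimethoxy-N1,N4-dimethylbutanediamide
Product: 5 meso-(2S,3R)-2-{(S)-[4-(benzyloxy)phenyl](hydroxy)methyl}-3-{(R)-[4-(benzyloxy)phenyl](hydroxy)methyl}-N1,N4-dimethoxy-N1,N4-dimethylbutanediamide
Conditions: Zn(BH4)2 (Et2O solution), CH2Cl2, −20 → 0 °C; aq. NH4Cl
Reagents that add atoms: none
Why: Chelation-controlled reduction of a 2-substituted 3-oxo amide: zinc ties the ketone and amide oxygens into a six-membered chelate and hydride enters anti to the substituent on C3, which should give the syn β-hydroxy amide at each end; since the two ends of meso 4 are mirror images, C2 and C2′ are set with opposite configuration in this one operation and 5 is again meso.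

**Step 4**
Reactants: 5 meso-(2S,3R)-2-{(S)-[4-(benzyloxy)phenyl](hydroxy)methyl}-3-{(R)-[4-(benzyloxy)phenyl](hydroxy)methyl}-N1,N4-dimethoxy-N1,N4-dimethylbutanediamide; 6 4-(benzyloxy)-1-bromo-2-fluorobenzene
Product: 8 meso-(2S,3R)-1,4-bis[4-(benzyloxy)-2-fluorophenyl]-2-{(S)-[4-(benzyloxy)phenyl](hydroxy)methyl}-3-{(R)-[4-(benzyloxy)phenyl](hydroxy)methyl}butane-1,4-dione, via [4-(benzyloxy)-2-fluorophenyl]lithium 7 (not isolated)
Conditions: 6 (4.4 equiv), n-BuLi, THF, −78 °C; then 5, −78 °C; aq. NH4Cl at −78 °C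
Reagents that add atoms: none
Why: Weinreb ketone synthesis: after the two hydroxyl groups are deprotonated, the aryllithium (kept at −78 °C to avoid loss of LiF) should add once to each N-methoxy-N-methylamide to give a chelated tetrahedral intermediate that collapses to the ketone only on work-up; C2, C3, C3′ and C2′ are not touched.

**Step 5**
Reactants: 8 meso-(2S,3R)-1,4-bis[4-(benzyloxy)-2-fluorophenyl]-2-{(S)-[4-(benzyloxy)phenyl](hydroxy)methyl}-3-{(R)-[4-(benzyloxy)phenyl](hydroxy)methyl}butane-1,4-dione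
Product: 10 (2S,3R,2′R,3′S)-7,7′-bis(benzyloxy)-2,2′-bis[4-(benzyloxy)phenyl]-[3,3′-bichromane]-4,4′-dione, via cis,cis-bis(flavanone) 9 (not isolated)
Conditions: KN(SiMe3)2 (2.1 equiv), THF, −40 → 0 °C; then DBU (0.2 equiv), CH2Cl2, 25 °C
Reagents that add atoms: none
Why: KN(SiMe3)2 turns both C2 hydroxyls into potassium alkoxides, each of which adds to the fluorine-bearing carbon (the future C8a) ortho to the C4 ketone on ring A to give a Meisenheimer adduct stabilized by that carbonyl, and loss of fluoride restores the arene (addition–elimination SNAr). The closest known reaction type is the cyclization of 3-hydroxy-1-(2-fluorophenyl)propan-1-ones to chroman-4-ones. Each ring C closes as a six-membered ring by exo attack of oxygen on an sp2 carbon (6-exo-trig); the seven-membered closure onto the fluoroarene of the other half and the reversible five-membered hemiketal with the distal ketone lead to no product. No stereocentre is created: C2 and C2′ keep their configuration because their C–O bonds are not broken, which gives cis,cis-9; DBU then epimerizes C3 and C3′ through the C4 enols, and the half-chair with the 2-aryl and the 3-substituent both equatorial drives each ring to 2,3-trans, that is to meso 10. The step needs ether closure to outrun retro-aldol cleavage and β-elimination of the aldolates; this is secured by the six-membered intramolecular transition state, by fluoride as the fastest SNAr leaving group next to the ortho carbonyl, by a non-nucleophilic base at low temperature, and by the 7-benzyloxy group being meta to the reacting carbon.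

**Step 6**
Reactants: 10 (2S,3R,2′R,3′S)-7,7′-bis(benzyloxy)-2,2′-bis[4-(benzyloxy)phenyl]-[3,3′-bichromane]-4,4′-dione
Product: 11 (2S,3R,2′R,3′S)-7,7′-dihydroxy-2,2′-bis(4-hydroxyphenyl)-[3,3′-bichromane]-4,4′-dione
Conditions: H2 (1 atm), Pd/C (10 %), EtOAc–THF, 25 °C
Reagents that add atoms: none
Why: Hydrogenolysis of the four benzyl aryl ethers over Pd/C under neutral conditions should release the four phenols without base, so the base-labile 4′-hydroxyflavanone units keep the configuration at C2, C3, C3′ and C2′.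

**Compound list**
1 | 4-(benzyloxy)benzoyl chloride | O=C(Cl)c1ccc(OCc2ccccc2)cc1 | starting material
2 | N-methoxy-N-methylacetamide | CC(=O)N(C)OC | starting material
3 | 3-[4-(benzyloxy)phenyl]-N-methoxy-N-methyl-3-oxopropanamide | CON(C)C(=O)CC(=O)c1ccc(OCc2ccccc2)cc1 | intermediate
4 | meso-(2R,3S)-2,3-bis[4-(benzyloxy)benzoyl]-N1,N4-dimethoxy-N1,N4-dimethylbutanediamide | O=C(c1ccc(OCc2ccccc2)cc1)[C@@H](C(=O)N(C)OC)[C@@H](C(=O)N(C)OC)C(=O)c1ccc(OCc2ccccc2)cc1 | intermediate
5 | meso-(2S,3R)-2-{(S)-[4-(benzyloxy)phenyl](hydroxy)methyl}-3-{(R)-[4-(benzyloxy)phenyl](hydroxy)methyl}-N1,N4-dimethoxy-N1,N4-dimethylbutanediamide (syn at each end) | O[C@H](c1ccc(OCc2ccccc2)cc1)[C@@H](C(=O)N(C)OC)[C@@H](C(=O)N(C)OC)[C@@H](O)c1ccc(OCc2ccccc2)cc1 | intermediate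
6 | 4-(benzyloxy)-1-bromo-2-fluorobenzene | Fc1cc(OCc2ccccc2)ccc1Br | starting material
7 | [4-(benzyloxy)-2-fluorophenyl]lithium | [Li]c1ccc(OCc2ccccc2)cc1F | intermediate
8 | meso-(2S,3R)-1,4-bis[4-(benzyloxy)-2-fluorophenyl]-2-{(S)-[4-(benzyloxy)phenyl](hydroxy)methyl}-3-{(R)-[4-(benzyloxy)phenyl](hydroxy)methyl}butane-1,4-dione | O[C@H](c1ccc(OCc2ccccc2)cc1)[C@@H](C(=O)c1ccc(OCc2ccccc2)cc1F)[C@@H](C(=O)c1ccc(OCc2ccccc2)cc1F)[C@@H](O)c1ccc(OCc2ccccc2)cc1 | intermediate
9 | (2S,3S,2′R,3′R)-7,7′-bis(benzyloxy)-2,2′-bis[4-(benzyloxy)phenyl]-[3,3′-bichromane]-4,4′-dione (meso; both rings 2,3-cis) | O=C1c2ccc(OCc3ccccc3)cc2O[C@H](c2ccc(OCc3ccccc3)cc2)[C@@H]1[C@H]1C(=O)c2ccc(OCc3ccccc3)cc2O[C@H]1c1ccc(OCc2ccccc2)cc1 | intermediate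
10 | (2S,3R,2′R,3′S)-7,7′-bis(benzyloxy)-2,2′-bis[4-(benzyloxy)phenyl]-[3,3′-bichromane]-4,4′-dione (meso; both rings 2,3-trans) | O=C1c2ccc(OCc3ccccc3)cc2O[C@H](c2ccc(OCc3ccccc3)cc2)[C@H]1[C@@H]1C(=O)c2ccc(OCc3ccccc3)cc2O[C@H]1c1ccc(OCc2ccccc2)cc1 | intermediate
11 | (2S,3R,2′R,3′S)-7,7′-dihydroxy-2,2′-bis(4-hydroxyphenyl)-[3,3′-bichromane]-4,4′-dione | O=C1c2ccc(O)cc2O[C@H](c2ccc(O)cc2)[C@H]1[C@@H]1C(=O)c2ccc(O)cc2O[C@H]1c1ccc(O)cc1 | target

**Totals**
Total step count: 6. Longest linear sequence: 6 steps (1/2 → 3 → 4 → 5 → 8 → 10 → 11).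

**Steps most likely to fail**

Step 5. The potassium aldolates may fragment by retro-aldol cleavage or β-elimination before the aryl ether closes, and the C2/C2′ configuration may be lost by retro-oxa-Michael ring opening while C3/C3′ are equilibrated. The fallback replaces SNAr by a copper-catalysed Ullmann etherification. It sets out from 5: iodine–magnesium exchange of 4-(benzyloxy)-2-bromo-1-iodobenzene with i-PrMgCl·LiCl (THF, −40 °C) gives [4-(benzyloxy)-2-bromophenyl]magnesium chloride F1, which is added to 5 in the manner of step 4 to give the dibromo diol diketone meso-1,4-bis[4-(benzyloxy)-2-bromophenyl]-2,3-bis{[4-(benzyloxy)phenyl](hydroxy)methyl}butane-1,4-dione F2. CuI (10 mol %), 3,4,7,8-tetramethyl-1,10-phenanthroline, Cs2CO3, toluene, 80 °C should then close both aryl ether bonds through copper alkoxides of low basicity, and the carbonate present equilibrates C3/C3′, so the sequence comes back to the route at 10.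

Step 2. The coupling may give the racemic and meso dimers without preference and the crystallization may fail to enrich the meso form; over-oxidation to the alkene or cyclization to a furan are further losses. The fallback moves the diastereomer selection to the configurationally stable diol stage. It sets out from 3: the dimer mixture, meso 4 together with rac-(2R,3R)-2,3-bis[4-(benzyloxy)benzoyl]-N1,N4-dimethoxy-N1,N4-dimethylbutanediamide F3, is reduced with Zn(BH4)2 as in step 3. Meso diol 5 is separated by chromatography from the twofold-symmetric racemic diol rac-(2S,3S)-2,3-bis{(S)-[4-(benzyloxy)phenyl](hydroxy)methyl}-N1,N4-dimethoxy-N1,N4-dimethylbutanediamide F4. F4 is re-oxidized with Dess–Martin periodinane to F3, equilibrated with Et3N and recycled; the fallback comes back to the route at 5.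

Step 4. The aryllithium may deprotonate α to the amide or trigger retro-aldol cleavage of the lithium aldolate instead of adding, may lose LiF to an aryne on warming, and may over-add by way of a γ-lactone formed from the C2 alkoxide and the distal amide. The fallback goes through the dialdehyde. It sets out from 5: Et3SiOSO2CF3 and 2,6-lutidine give the bis(triethylsilyl) ether of 5 F5; i-Bu2AlH (THF, −78 °C) reduces both Weinreb amides to the dialdehyde 2,3-bis{[4-(benzyloxy)phenyl](triethylsilyloxy)methyl}butanedial F6; 7 adds at −78 °C to give the bis-carbinol 1,4-bis[4-(benzyloxy)-2-fluorophenyl]-2,3-bis{[4-(benzyloxy)phenyl](triethylsilyloxy)methyl}butane-1,4-diol F7 (a mixture at the two new carbinol carbons, of no consequence); Dess–Martin periodinane gives the bis(triethylsilyl) ether of 8 F8; HF·pyridine removes the silyl groups and the fallback comes back to the route at 8. Epimerization at C3/C3′ in F6 is harmless, since these centres are equilibrated in step 5.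

**Further compounds**
F1 | step 5 | [4-(benzyloxy)-2-bromophenyl]magnesium chloride | Brc1cc(OCc2ccccc2)ccc1[Mg]Cl
F2 | step 5 | meso-(2S,3R)-1,4-bis[4-(benzyloxy)-2-bromophenyl]-2-{(S)-[4-(benzyloxy)phenyl](hydroxy)methyl}-3-{(R)-[4-(benzyloxy)phenyl](hydroxy)methyl}butane-1,4-dione | O[C@H](c1ccc(OCc2ccccc2)cc1)[C@@H](C(=O)c1ccc(OCc2ccccc2)cc1Br)[C@@H](C(=O)c1ccc(OCc2ccccc2)cc1Br)[C@@H](O)c1ccc(OCc2ccccc2)cc1
F3 | step 2 | rac-(2R,3R)-2,3-bis[4-(benzyloxy)benzoyl]-N1,N4-dimethoxy-N1,N4-dimethylbutanediamide (one enantiomer drawn) | O=C(c1ccc(OCc2ccccc2)cc1)[C@@H](C(=O)N(C)OC)[C@H](C(=O)N(C)OC)C(=O)c1ccc(OCc2ccccc2)cc1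
F4 | step 2 | rac-(2S,3S)-2,3-bis{(S)-[4-(benzyloxy)phenyl](hydroxy)methyl}-N1,N4-dimethoxy-N1,N4-dimethylbutanediamide (one enantiomer drawn) | O[C@H](c1ccc(OCc2ccccc2)cc1)[C@@H](C(=O)N(C)OC)[C@H](C(=O)N(C)OC)[C@H](O)c1ccc(OCc2ccccc2)cc1
F5 | step 4 | meso-(2S,3R)-2-{(S)-[4-(benzyloxy)phenyl](triethylsilyloxy)methyl}-3-{(R)-[4-(benzyloxy)phenyl](triethylsilyloxy)methyl}-N1,N4-dimethoxy-N1,N4-dimethylbutanediamide | CC[Si](CC)(CC)O[C@H](c1ccc(OCc2ccccc2)cc1)[C@@H](C(=O)N(C)OC)[C@@H](C(=O)N(C)OC)[C@@H](O[Si](CC)(CC)CC)c1ccc(OCc2ccccc2)cc1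
F6 | step 4 | meso-2,3-bis{[4-(benzyloxy)phenyl](triethylsilyloxy)methyl}butanedial | CC[Si](CC)(CC)O[C@H](c1ccc(OCc2ccccc2)cc1)[C@@H](C=O)[C@@H](C=O)[C@@H](O[Si](CC)(CC)CC)c1ccc(OCc2ccccc2)cc1
F7 | step 4 | 1,4-bis[4-(benzyloxy)-2-fluorophenyl]-2,3-bis{[4-(benzyloxy)phenyl](triethylsilyloxy)methyl}butane-1,4-diol (C1 and C4 unassigned) | CC[Si](CC)(CC)O[C@H](c1ccc(OCc2ccccc2)cc1)[C@@H](C(O)c1ccc(OCc2ccccc2)cc1F)[C@@H](C(O)c1ccc(OCc2ccccc2)cc1F)[C@@H](O[Si](CC)(CC)CC)c1ccc(OCc2ccccc2)cc1
F8 | step 4 | meso-1,4-bis[4-(benzyloxy)-2-fluorophenyl]-2,3-bis{[4-(benzyloxy)phenyl](triethylsilyloxy)methyl}butane-1,4-dione | CC[Si](CC)(CC)O[C@H](c1ccc(OCc2ccccc2)cc1)[C@@H](C(=O)c1ccc(OCc2ccccc2)cc1F)[C@@H](C(=O)c1ccc(OCc2ccccc2)cc1F)[C@@H](O[Si](CC)(CC)CC)c1ccc(OCc2ccccc2)cc1
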